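The product made so far, target plus isomer of the product, is the measure here, and it counts against the whole substrate charge.

the same everywhere: substrate 0.010 M (fed, over 4.0 min)
- delta: free catalyst 100 µM; the very flask that is asked about, followed so far
- eta: free catalyst 67 µM; run made earlier
- flask: free catalyst 100 µM; time 15 min

- delta (time / min: substrate / %, target / %, isomer of the product / %): 0.417: 9.5, 0.4, 0.3; 1.00: 22.2, 2.7, 0; 2.00: 42.8, 6.2, 0; 3.00: 63.6, 10.7, 0.8; 5.00: 80.3, 19.4, 0.9
- eta (time / min: substrate / %, target / %, isomer of the product / %): 1.00: 22.1, 3.5, 1.0; 2.50: 54.4, 8.1, 0; 5.00: 80.1, 17.9, 1.6; 8.00: 71.1, 26.8, 3.4; 10.0: 66.7, 31.1, 3.3

(standard deviation of a reading: 0.5 percentage points)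

- what was read earlier has a scatter of 0.5 percentage points, one standard deviation
- the reaction counts as stopped when no species that holds the substrate changes by six tenths of a point or more over the second half of the time
- percentages count the whole charge, also what has not yet gone in

- at 15 min, what has stopped the reaction, if anything has (forward and back rates have come level / it is still moving / no working catalyst is left / all of the substrate has reacted)
- conversion of substrate at 15 min
- amount of target at 15 min, in percent of the substrate charged
- amount of isomer of the product at 15 min, in percent of the substrate charged

The first setting to turn is the catalyst. At 5.00 min, flask eta holds 19.5 % of product. By hand, a rate proportional to catalyst would give flask delta, with 1.49 times the charge, 29.1 %. Flask delta holds 20.3 %. Those two readings give the catalyst leverage, 0.100. It is the logarithm of the product ratio divided by the logarithm of the catalyst ratio at one clock reading, so time drops out: an apparent order in catalyst. It is a rough reading: the gap of 0.8 percentage points rests on four readings, so it carries a scatter of 1 point, which is more than the gap itself.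

The second setting is time. Flask eta reaches 34.4 % of product at 10.0 min, a gain of 15 points while the clock reaches twice its reading. My own reckoning assumes equal gains for equal factors of time. Eta then stands near 43.1 % at 15 min, and leverage lifts flask delta to 44.9 %. With eta's isomer share of 9.59 %, that is 40.6 % target and 4.31 % isomer. Over the second half of the time the clock doubles again, so flask delta gains about 15 points against the limit of 0.6: still moving.

The forecast says it is still moving, with conversion 42 %, target 38 % and isomer 4 %, expecting delta to “track eta, slightly ahead”. Its conversion lies below mine.

    catalyst intermediate A ⇌ catalyst intermediate B (K = 0.800, k = 1.60 /s)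
    2 free catalyst → spent catalyst (k = 410 /M/s)
    target ⇌ isomer of the product (K = 0.110, k = 0.00180 /s)
    substrate + free catalyst → catalyst intermediate A (k = 190 /M/s)
    catalyst intermediate B → free catalyst + target (k = 84.0 /s)

Flask delta gives it is still moving, with conversion 43.7 %, target 39.5 % and isomer 4.19 %. At 15.0 min, spent catalyst holds 96.3 % of the catalyst charged and free catalyst 2.20 %, which the conversion figure does not show. Leverage credits the extra catalyst over eta with 1.7 points of this conversion. A neighbour flask holds 2.5 × 10⁻⁵ M of free catalyst, a quarter of this charge. Leverage turns the conversion of flask delta into 38.1 % for it. That neighbour flask reaches 36.8 %.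

All runs were computed with constants of no real substance, noise included.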